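## Structural features

The target is a 5,7-dihydroxyisoflavone: a benzopyran-4-one (benzo ring A fused to pyranone ring C) whose C3 is bonded directly to C5 of a 2,2-dimethylchroman (aromatic ring B fused to dihydropyran ring D). Ring B carries substituents on five contiguous carbons: C4a and C8a belong to ring D, C5 holds the pyranone, C7 a methoxy group and C8 a free phenol, so only C6 bears hydrogen. The single stereocentre is chroman C3, an (S)-configured secondary carbinol between the quaternary C2 (gem-dimethyl, bonded to O1) and the benzylic C4 methylene. No neighbouring stereocentre exists from which it could be relayed. The fragile groups are the three phenols (the guaiacol-type phenol of ring B is easily oxidised), the pyranone (opened by hydroxide or alkoxide at C2, reducible at C2=C3) and, under forcing acid, the carbinol next to the tertiary ether carbon. The real difficulty is to place five different groups correctly on ring B and to set an isolated carbinol centre with absolute control. The key step uses the fact that C3 is the reduced form of a ketone whose C2 flank has no hydrogen and whose C4 flank is benzylic. An ester on C2 can therefore only be the electrophile and an ester-activated C4 only the nucleophile, so ring D closes at C3–C4 in one direction, and the ketone offers a tertiary-against-methylene contrast to a chiral reductant.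

## Logic of the disconnections

22 to 21: the three O–benzyl bonds (C5 and C7 of the chromenone, C8 of the chroman) are cut. One protecting group for all phenols allows a single neutral hydrogenolysis as the last step, so no free electron-rich phenol meets base, oxidant or acid earlier. The forward step must stop before C2=C3 of ring C is reduced.

21 to 19 (through 20): the bonds cut are O1–C2 of ring C and the bond from pyranone C3 to chroman C5, the aryl group returning to the former β-carbon of an enone. An oxidative 1,2-aryl shift turns an aldehyde-derived carbon into C2 and delivers the hindered aryl–C3 bond without a cross-coupling partner. The forward step needs ring B to migrate well (it is para-alkoxy-substituted), the free ortho phenol of ring A to close onto the acetal carbon, and the C3 hydroxyl to tolerate oxidant and acid.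

19 to 16 plus 18: the Cα=Cβ bond is cut by a retro-aldol condensation, which splits the molecule into two halves of similar size; 18 goes back to 17 by removal of two benzyl groups. The forward step requires that only 18 can enolise and that 16 tolerates hydroxide.

16 to 14 (through 15): the C3–H bond and the acetal C–O bonds are cut. The only stereocentre becomes a ketone with sharply different flanks, so it can be set by catalyst control on an achiral substrate. The aldehyde must stay masked until all hydride is destroyed.

14 to 13: the bond from C4 to the ester carbon is cut. The ester is only an activating group for ring closure; its removal must be near neutral to spare the acetal and the enolisable ketone.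

13 to 12 (key): C3–C4 of ring D is cut, which opens the ring to two side chains on ring B and leaves no stereochemistry. The forward step needs at least one equivalent of strong base and a masked aldehyde.

12 to 8 (through 11, 10 and 9): the two-carbon ester chain is traced to an allyl group by C=C cleavage and oxidation-level adjustment. The gain is that an allyl group can be placed by a sigmatropic shift. The oxidations must spare ring B and the acetal.

8 to 6 plus 7: the ether bond from the ring B oxygen to the quaternary carbon (future O1–C2) is cut, so the quaternary centre and its ester arrive in one commercial piece. The forward step is a substitution at a tertiary α-bromo ester by a hindered phenoxide.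

6 to 5 to 4: the acetal is removed and then the aryl–allyl bond (future C4a–C4) is cut in a retro-Claisen sense. The phenol oxygen has only one free ortho position, and it is the required one.

4 to 2 plus 3, and 2 to 1: two ether bonds are cut. The two phenols of 1 differ in acidity, so the forward benzylation must take only the one para to the aldehyde.

## Other disconnections considered

Alternative 1: The cut is the aryl ether bond O1–C8a of ring D, made last on the complete isoflavone. The open-chain phenol A2, (2S)-1-[2-(5,7-diacetoxy-4-oxo-4H-chromen-3-yl)-5-hydroxy-4-methoxyphenyl]-3-hydroxy-3-methylbutan-2-yl acetate, would be oxidised at constant current in hexafluoroisopropanol. The phenoxonium ion should be captured by the tertiary hydroxyl at C8a to give A1, (3S)-5-(5,7-diacetoxy-4-oxo-4H-chromen-3-yl)-8-hydroxy-7-methoxy-2,2-dimethylchroman-3-yl acetate, and ester cleavage would then give 22.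
- In favour: no prefunctionalisation of ring B, no protecting group on the C8 phenol, no chemical oxidant. The carbinol would come from asymmetric dihydroxylation of a prenyl group, which is arguably more predictable than the ketone reduction of the chosen plan; on this point the alternative is the better one. The step count would probably be lower as well.
- Against: the phenoxonium ion carries positive charge both ortho (C8a) and para (C5) to the oxidised oxygen, and the tertiary hydroxyl can reach either through a six-membered ring. Para attack would give a dearomatised dienone that cannot rearomatise. The product A1 has one more alkoxy donor than A2, so it should be oxidised more easily than the substrate. Intramolecular dehydrogenative etherification of a phenol by an aliphatic alcohol has far less precedent than anodic C–C coupling.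
- Comparison: the chosen plan places its uncertain ring closure early, on a simple arene, with a single possible direction and an irreversible deprotonation as driving force. The alternative concentrates the risk in a late step on the most valuable intermediate.

Alternative 2: The cut is O1–C8a of ring C, with a trifluorophenyl ring standing in for phloroglucinol. The hydroxymethylene ketone A4, 2-[(3S)-8-benzyloxy-3-(tert-butyldimethylsilyloxy)-7-methoxy-2,2-dimethylchroman-5-yl]-3-hydroxy-1-(2,4,6-trifluorophenyl)prop-2-en-1-one, would be deprotonated by carbonate. Its enolate oxygen should displace an ortho fluoride to give A3, 3-[(3S)-8-benzyloxy-3-(tert-butyldimethylsilyloxy)-7-methoxy-2,2-dimethylchroman-5-yl]-5,7-difluoro-4H-chromen-4-one.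
- In favour: addition–elimination closure onto an ortho-fluoroaryl ketone is dependable, the two ortho fluorides are equivalent, and no thallium is needed. In certainty of the ring-closing event and in toxicity the alternative is the equal or the better of the chosen plan.
- Against: A3 still needs both remaining fluorides exchanged for oxygen. The first alkoxy group deactivates the ring toward the second exchange, and the pyranone is itself attacked at C2 by hard oxygen nucleophiles with ring opening. A silyl and a benzyl group must then be removed. A4 also requires a one-carbon homologation of the ring B aldehyde to an arylacetyl unit, and the chroman half still has to be made.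
- Comparison: the step count would be similar or higher. The chosen plan builds ring C with all oxygens already in place and ends with one hydrogenolysis.

Alternative 3: The cut is C4–C4a of ring D. The epoxy aryl ether A6, methyl 2-[4-benzyloxy-3-methoxy-5-({2-[(2S)-oxiran-2-yl]propan-2-yl}oxy)phenyl]acetate, would be ionised in hexafluoroisopropanol, with catalytic Sc(OTf)3 if required. The ring B carbon para to the methoxy group should attack the terminal epoxide carbon to give A5, methyl 2-[(3S)-8-benzyloxy-3-hydroxy-7-methoxy-2,2-dimethylchroman-5-yl]acetate.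
- In favour: ring D and the free C3 hydroxyl appear in one step, the stereocentre is preset and not touched by the bond formation, and the allyl transfer, alkene cleavage, esterification and decarboxylation of the chosen plan are avoided. In step economy the alternative is better. Having the stereocentre fixed before ring closure is at least an equal.
- Against: the closure is an endo opening at the primary carbon. It competes with 5-exo attack at the internal carbon (a dihydrobenzofuran), with solvent capture of the epoxide, and with acid ionisation of the tertiary alkyl aryl ether, which is a good leaving group under exactly these conditions. The enantiopure terminal epoxide next to a quaternary carbon is not a trivial building block, and its 1,1-dimethylallyl ether precursor is prone to sigmatropic rearrangement.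
- Comparison: the Dieckmann closure offers no regiochemical choice at all and starts from robust ethers and esters, at the price of more steps and a later stereoselective reduction.

Key step: step 9

**Remarks on the chemistry.**
- The ring B aldehyde is carried as its 5,5-dimethyl-1,3-dioxane acetal, not as an open-chain dimethyl acetal. Six-membered 2-aryl acetals of this kind tolerate the buffered chlorite oxidation of step 7 and the hot aqueous medium of step 10, and still fall off in dilute mineral acid.
- The C3 ketone is reduced with an oxazaborolidine catalyst. Transfer-hydrogenation catalysts of the RuCl(p-cymene)(TsDPEN) type draw their selectivity from an aryl group bonded directly to the carbonyl carbon, which 14 lacks; the oxazaborolidine reads the purely steric tertiary-against-methylene contrast.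
- 13 is written as the keto tautomer although it should exist largely as the C3–C4 enol.

## Route

Step 1
Reactants: 1 5-hydroxyvanillin (3,4-dihydroxy-5-methoxybenzaldehyde)
Product: 2 4-benzyloxy-3-hydroxy-5-methoxybenzaldehyde
Conditions: BnBr (1.05 equiv), Li2CO3 (1.1 equiv), DMF, 45 °C
Reagents that add atoms: benzyl bromide, BrCc1ccccc1
Why: Williamson etherification under acidity control: the hydroxyl para to the aldehyde is clearly the more acidic, and one equivalent of a weak, sparingly soluble base should generate and alkylate only that phenoxide.

Step 2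
Reactants: 2 4-benzyloxy-3-hydroxy-5-methoxybenzaldehyde; 3 allyl bromide
Product: 4 3-allyloxy-4-benzyloxy-5-methoxybenzaldehyde
Conditions: K2CO3, DMF, 50 °C
Reagents that add atoms: none
Why: Williamson O-allylation of the one remaining phenol; the aldehyde has no α-hydrogen and is inert to carbonate.

Step 3
Reactants: 4 3-allyloxy-4-benzyloxy-5-methoxybenzaldehyde
Product: 5 2-allyl-4-benzyloxy-3-hydroxy-5-methoxybenzaldehyde
Conditions: PhNEt2, 190 °C, Ar
Reagents that add atoms: none
Why: Aromatic Claisen rearrangement ([3,3] shift, then tautomerisation); of the two positions ortho to the allyloxy group one carries the benzyloxy group, so the allyl group should arrive at C2 between the oxygen and the formyl group, which is the future C4a–C4 bond.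

Step 4
Reactants: 5 2-allyl-4-benzyloxy-3-hydroxy-5-methoxybenzaldehyde
Product: 6 2-allyl-6-benzyloxy-3-(5,5-dimethyl-1,3-dioxan-2-yl)-5-methoxyphenol
Conditions: 2,2-dimethylpropane-1,3-diol, PPTS (cat.), toluene, reflux, Dean–Stark
Reagents that add atoms: 2,2-dimethylpropane-1,3-diol, OCC(C)(C)CO
Why: Acid-catalysed acetalisation driven by azeotropic removal of water; the weak acid PPTS should leave the ortho-allylphenol uncyclised.

Step 5
Reactants: 6 2-allyl-6-benzyloxy-3-(5,5-dimethyl-1,3-dioxan-2-yl)-5-methoxyphenol; 7 methyl 2-bromo-2-methylpropanoate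
Product: 8 methyl 2-[2-allyl-6-benzyloxy-3-(5,5-dimethyl-1,3-dioxan-2-yl)-5-methoxyphenoxy]-2-methylpropanoate
Conditions: 7 (3 equiv), Cs2CO3 (3 equiv), DMF, 60 °C
Reagents that add atoms: none
Why: O-alkylation of a caesium phenoxide by a tertiary α-bromo ester (the reaction used for aryloxyisobutyrates); the adjacent carbonyl makes the substitution possible, and excess bromide compensates for its loss by elimination.

Step 6
Reactants: 8 methyl 2-[2-allyl-6-benzyloxy-3-(5,5-dimethyl-1,3-dioxan-2-yl)-5-methoxyphenoxy]-2-methylpropanoate
Product: 10 methyl 2-[6-benzyloxy-3-(5,5-dimethyl-1,3-dioxan-2-yl)-5-methoxy-2-(2-oxoethyl)phenoxy]-2-methylpropanoate, via diol 9 (not isolated)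
Conditions: OsO4 (2 mol %), NaIO4 (4 equiv), 2,6-lutidine (2 equiv), dioxane/H2O 3:1, rt
Reagents that add atoms: OsO4, O=[Os](=O)(=O)=O (delivers the oxygen atoms of 9 and so the carbonyl oxygen of 10); sodium periodate, [Na+].[O-]I(=O)(=O)=O (terminal oxidant that restores OsO4)
Why: Lemieux–Johnson oxidation (dihydroxylation, then periodate glycol cleavage); osmylation is specific for the alkene and should leave the electron-rich ring B alone, where ozone might not, and the lutidine-buffered medium is safe for the acetal.

Step 7
Reactants: 10 methyl 2-[6-benzyloxy-3-(5,5-dimethyl-1,3-dioxan-2-yl)-5-methoxy-2-(2-oxoethyl)phenoxy]-2-methylpropanoate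
Product: 11 2-[3-benzyloxy-6-(5,5-dimethyl-1,3-dioxan-2-yl)-4-methoxy-2-(2-methoxy-1,1-dimethyl-2-oxoethoxy)phenyl]acetic acid
Conditions: NaClO2, NaH2PO4, 2-methyl-2-butene, t-BuOH/H2O, 0 °C
Reagents that add atoms: sodium chlorite, [Na+].[O-]Cl=O
Why: Pinnick oxidation; chlorous acid oxidises the aldehyde without enolising it, the alkene scavenger removes hypochlorite before it can chlorinate ring B, and the cold phosphate-buffered medium should be tolerated by the six-membered aryl acetal.

Step 8
Reactants: 11 2-[3-benzyloxy-6-(5,5-dimethyl-1,3-dioxan-2-yl)-4-methoxy-2-(2-methoxy-1,1-dimethyl-2-oxoethoxy)phenyl]acetic acid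
Product: 12 methyl 2-[3-benzyloxy-6-(5,5-dimethyl-1,3-dioxan-2-yl)-4-methoxy-2-(2-methoxy-1,1-dimethyl-2-oxoethoxy)phenyl]acetate
Conditions: MeI, K2CO3, DMF, rt
Reagents that add atoms: iodomethane, CI
Why: Carboxylate O-alkylation; it is basic and non-aqueous, so acetal and hindered ester are untouched, and it gives two methyl esters so that ester exchange in the next step has no consequence.

Step 9
Reactants: 12 methyl 2-[3-benzyloxy-6-(5,5-dimethyl-1,3-dioxan-2-yl)-4-methoxy-2-(2-methoxy-1,1-dimethyl-2-oxoethoxy)phenyl]acetate
Product: 13 methyl 8-benzyloxy-5-(5,5-dimethyl-1,3-dioxan-2-yl)-7-methoxy-2,2-dimethyl-3-oxochroman-4-carboxylate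
Conditions: KOC(CH3)3 (2.2 equiv), THF (0.02 M), 0 °C to rt; AcOH, 0 °C
Reagents that add atoms: none
Why: The base removes a proton from the only acidic carbon, the benzylic methylene of the arylacetate (future C4), and the ester enolate adds to the carbonyl of the aryloxyisobutyrate ester (future C3); loss of methoxide from the tetrahedral intermediate forms the C3–C4 bond. This is an intramolecular Claisen (Dieckmann) condensation, closest in type to the known closures of ortho-(alkoxycarbonylmethyl)aryloxy esters to chroman-3-ones. Ring D closes in the 6-exo-trig mode with the enolate double bond outside the new ring, and the ortho placement of the two chains on ring B, with the hindered ether bond turned out of the ring plane, holds nucleophile and electrophile close together. No stereocentre of fixed configuration results, because C3 appears as a carbonyl and C4 is doubly activated and largely enolised. The step needs selectivity of direction and of ring size, and the substrate secures both: the isobutyrate carbon has no hydrogen, so only one enolate and only the six-membered ring are possible. High dilution disfavours the intermolecular condensation, and the second equivalent of base converts 13 into its enolate, which pulls the equilibrium forward and protects the product from retro-Claisen cleavage. Benzyl ether, methyl ether and acetal are inert to alkoxide, and the acetic acid quench is too weak to open the acetal.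

Step 10
Reactants: 13 methyl 8-benzyloxy-5-(5,5-dimethyl-1,3-dioxan-2-yl)-7-methoxy-2,2-dimethyl-3-oxochroman-4-carboxylate
Product: 14 8-benzyloxy-5-(5,5-dimethyl-1,3-dioxan-2-yl)-7-methoxy-2,2-dimethylchroman-3-one
Conditions: LiCl (3 equiv), H2O (3 equiv), DMSO, 130 °C, Ar
Reagents that add atoms: none
Why: Krapcho dealkoxycarbonylation: chloride attacks the ester methyl group, the β-keto carboxylate loses CO2 and water protonates the enolate; the near-neutral medium spares the acetal, and exclusion of air protects the readily enolised benzylic ketone.

Step 11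
Reactants: 14 8-benzyloxy-5-(5,5-dimethyl-1,3-dioxan-2-yl)-7-methoxy-2,2-dimethylchroman-3-one
Product: 16 (3S)-8-benzyloxy-3-hydroxy-7-methoxy-2,2-dimethylchroman-5-carbaldehyde, via acetal alcohol 15 (not isolated)
Conditions: (R)-2-methyl-CBS-oxazaborolidine (20 mol %), BH3·SMe2, THF, −20 °C; MeOH; then 2 M HCl, THF, rt
Reagents that add atoms: water, O (the carbonyl oxygen of 16 after acetal hydrolysis)
Why: Corey–Bakshi–Shibata reduction followed by acetal hydrolysis in the same flask; the ketone should bind the ring boron through the lone pair on the side of the small C4 methylene, so that the nitrogen-bound borane delivers hydride to the Re face of C3, and by the usual correlation the (R)-catalyst then gives the (S)-carbinol when the large flank (quaternary C2) also has CIP priority. Methanol destroys every B–H bond before the acid releases the aldehyde.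

Step 12
Reactants: 17 2,4,6-trihydroxyacetophenone
Product: 18 1-[2,4-bis(benzyloxy)-6-hydroxyphenyl]ethanone
Conditions: BnBr (2.1 equiv), K2CO3, DMF, rt
Reagents that add atoms: benzyl bromide, BrCc1ccccc1
Why: Williamson etherification; after the first two hydroxyls are benzylated, the last one stays hydrogen-bonded to the acetyl carbonyl and is much less nucleophilic, so it remains free for the later ring closure.

Step 13
Reactants: 16 (3S)-8-benzyloxy-3-hydroxy-7-methoxy-2,2-dimethylchroman-5-carbaldehyde; 18 1-[2,4-bis(benzyloxy)-6-hydroxyphenyl]ethanone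
Product: 19 (E)-1-[2,4-bis(benzyloxy)-6-hydroxyphenyl]-3-[(3S)-8-benzyloxy-3-hydroxy-7-methoxy-2,2-dimethylchroman-5-yl]prop-2-en-1-one
Conditions: KOH, EtOH/THF, rt
Reagents that add atoms: none
Why: Claisen–Schmidt condensation: only the methyl ketone can enolise, the aldehyde has no α-hydrogen, and dehydration gives the conjugated (E)-enone; in strong base the product is held as its phenoxide, which should prevent closure to a flavanone.

Step 14
Reactants: 19 (E)-1-[2,4-bis(benzyloxy)-6-hydroxyphenyl]-3-[(3S)-8-benzyloxy-3-hydroxy-7-methoxy-2,2-dimethylchroman-5-yl]prop-2-en-1-one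
Product: 21 5,7-bis(benzyloxy)-3-[(3S)-8-benzyloxy-3-hydroxy-7-methoxy-2,2-dimethylchroman-5-yl]-4H-chromen-4-one, via rearranged dimethyl acetal 20 (not isolated)
Conditions: Tl(NO3)3·3H2O (1.2 equiv), MeOH/HC(OMe)3, rt; then 10% aq HCl, 55 °C
Reagents that add atoms: methanol, CO (supplies the two methoxy groups of 20, which leave again on ring closure; no atom of it remains in 21)
Why: Oxidative 1,2-aryl migration of a chalcone: methoxythallation of the enone, shift of the para-alkoxy-substituted ring B from Cβ to Cα with loss of monovalent thallium, and capture by methanol give the β-keto acetal 20. Acid then lets the free ring A phenol close onto the acetal carbon and eliminate methanol to the pyranone. The new centre of 20 is formed without control and disappears on aromatisation of ring C; thallium salts are highly toxic and call for contained handling and waste treatment.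

Step 15
Reactants: 21 5,7-bis(benzyloxy)-3-[(3S)-8-benzyloxy-3-hydroxy-7-methoxy-2,2-dimethylchroman-5-yl]-4H-chromen-4-one
Product: 22 5,7-dihydroxy-3-[(3S)-3,8-dihydroxy-7-methoxy-2,2-dimethylchroman-5-yl]-4H-chromen-4-one
Conditions: H2 (1 atm), 10% Pd/C, EtOAc/MeOH, rt
Reagents that add atoms: none
Why: Catalytic hydrogenolysis of three aryl benzyl ethers; these should cleave faster than the tetrasubstituted, vinylogous-ester C2=C3 bond is reduced, and the C3 carbinol is not benzylic, so its configuration is not at risk.

## Compound list

1 | 5-hydroxyvanillin (3,4-dihydroxy-5-methoxybenzaldehyde) | COc1cc(C=O)cc(O)c1O | starting material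
2 | 4-benzyloxy-3-hydroxy-5-methoxybenzaldehyde | COc1cc(C=O)cc(O)c1OCc1ccccc1 | intermediate
3 | allyl bromide | C=CCBr | starting material
4 | 3-allyloxy-4-benzyloxy-5-methoxybenzaldehyde | COc1cc(C=O)cc(OCC=C)c1OCc1ccccc1 | intermediate
5 | 2-allyl-4-benzyloxy-3-hydroxy-5-methoxybenzaldehyde | COc1cc(C=O)c(CC=C)c(O)c1OCc1ccccc1 | intermediate
6 | 2-allyl-6-benzyloxy-3-(5,5-dimethyl-1,3-dioxan-2-yl)-5-methoxyphenol | COc1cc(C2OCC(C)(C)CO2)c(CC=C)c(O)c1OCc1ccccc1 | intermediate
7 | methyl 2-bromo-2-methylpropanoate | COC(=O)C(C)(C)Br | starting material
8 | methyl 2-[2-allyl-6-benzyloxy-3-(5,5-dimethyl-1,3-dioxan-2-yl)-5-methoxyphenoxy]-2-methylpropanoate | COC(=O)C(C)(C)Oc1c(CC=C)c(C2OCC(C)(C)CO2)cc(OC)c1OCc1ccccc1 | intermediate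
9 | methyl 2-[6-benzyloxy-2-(2,3-dihydroxypropyl)-3-(5,5-dimethyl-1,3-dioxan-2-yl)-5-methoxyphenoxy]-2-methylpropanoate (racemic at the carbinol carbon) | COC(=O)C(C)(C)Oc1c(CC(O)CO)c(C2OCC(C)(C)CO2)cc(OC)c1OCc1ccccc1 | intermediate (not isolated)
10 | methyl 2-[6-benzyloxy-3-(5,5-dimethyl-1,3-dioxan-2-yl)-5-methoxy-2-(2-oxoethyl)phenoxy]-2-methylpropanoate | COC(=O)C(C)(C)Oc1c(CC=O)c(C2OCC(C)(C)CO2)cc(OC)c1OCc1ccccc1 | intermediate
11 | 2-[3-benzyloxy-6-(5,5-dimethyl-1,3-dioxan-2-yl)-4-methoxy-2-(2-methoxy-1,1-dimethyl-2-oxoethoxy)phenyl]acetic acid | COC(=O)C(C)(C)Oc1c(CC(=O)O)c(C2OCC(C)(C)CO2)cc(OC)c1OCc1ccccc1 | intermediate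
12 | methyl 2-[3-benzyloxy-6-(5,5-dimethyl-1,3-dioxan-2-yl)-4-methoxy-2-(2-methoxy-1,1-dimethyl-2-oxoethoxy)phenyl]acetate | COC(=O)Cc1c(C2OCC(C)(C)CO2)cc(OC)c(OCc2ccccc2)c1OC(C)(C)C(=O)OC | intermediate
13 | methyl 8-benzyloxy-5-(5,5-dimethyl-1,3-dioxan-2-yl)-7-methoxy-2,2-dimethyl-3-oxochroman-4-carboxylate (C4 enolisable, no fixed configuration) | COC(=O)C1C(=O)C(C)(C)Oc2c(OCc3ccccc3)c(OC)cc(C3OCC(C)(C)CO3)c21 | intermediate
14 | 8-benzyloxy-5-(5,5-dimethyl-1,3-dioxan-2-yl)-7-methoxy-2,2-dimethylchroman-3-one | O=C1Cc2c(C3OCC(C)(C)CO3)cc(OC)c(OCc3ccccc3)c2OC1(C)C | intermediate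
15 | (3S)-8-benzyloxy-5-(5,5-dimethyl-1,3-dioxan-2-yl)-7-methoxy-2,2-dimethylchroman-3-ol | COc1cc(C2OCC(C)(C)CO2)c2c(c1OCc1ccccc1)OC(C)(C)[C@@H](O)C2 | intermediate (not isolated)
16 | (3S)-8-benzyloxy-3-hydroxy-7-methoxy-2,2-dimethylchroman-5-carbaldehyde | COc1cc(C=O)c2c(c1OCc1ccccc1)OC(C)(C)[C@@H](O)C2 | intermediate
17 | 2,4,6-trihydroxyacetophenone | CC(=O)c1c(O)cc(O)cc1O | starting material
18 | 1-[2,4-bis(benzyloxy)-6-hydroxyphenyl]ethanone | CC(=O)c1c(O)cc(OCc2ccccc2)cc1OCc1ccccc1 | intermediate
19 | (E)-1-[2,4-bis(benzyloxy)-6-hydroxyphenyl]-3-[(3S)-8-benzyloxy-3-hydroxy-7-methoxy-2,2-dimethylchroman-5-yl]prop-2-en-1-one | COc1cc(/C=C/C(=O)c2c(O)cc(OCc3ccccc3)cc2OCc2ccccc2)c2c(c1OCc1ccccc1)OC(C)(C)[C@@H](O)C2 | intermediate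
20 | 1-[2,4-bis(benzyloxy)-6-hydroxyphenyl]-2-[(3S)-8-benzyloxy-3-hydroxy-7-methoxy-2,2-dimethylchroman-5-yl]-3,3-dimethoxypropan-1-one (both epimers at C2 of the propanone) | COc1cc(C(C(OC)OC)C(=O)c2c(O)cc(OCc3ccccc3)cc2OCc2ccccc2)c2c(c1OCc1ccccc1)OC(C)(C)[C@@H](O)C2 | intermediate (not isolated)
21 | 5,7-bis(benzyloxy)-3-[(3S)-8-benzyloxy-3-hydroxy-7-methoxy-2,2-dimethylchroman-5-yl]-4H-chromen-4-one | COc1cc(-c2coc3cc(OCc4ccccc4)cc(OCc4ccccc4)c3c2=O)c2c(c1OCc1ccccc1)OC(C)(C)[C@@H](O)C2 | intermediate
22 | 5,7-dihydroxy-3-[(3S)-3,8-dihydroxy-7-methoxy-2,2-dimethylchroman-5-yl]-4H-chromen-4-one (CNP0277645.1) | COc1cc(-c2coc3cc(O)cc(O)c3c2=O)c2c(c1O)OC(C)(C)[C@@H](O)C2 | target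

## Step count and least certain steps

Total: 15 steps. Longest linear sequence: 14 steps (steps 1 to 11 and 13 to 15; step 12 is the one-step side branch).

**Step 9 (key step).** The most likely failure is slow addition of the enolate to the α,α-disubstituted, sterically shielded ester carbonyl, so that intermolecular condensation or base-induced decomposition outruns ring closure. Cleavage of the β-keto ester by alkoxide if the enolate is not fully formed is the second concern. The fallback gives up the C3–C4 closure, builds ring D as a chromene and sets C3 by epoxidation. It sets out from 2 and comes back at 15, which is then isolated and hydrolysed to 16 with dilute HCl. Phenol 2 is alkylated with 3-chloro-3-methylbut-1-yne (CuCl2 cat., DBU, MeCN, 0 °C) to 4-benzyloxy-3-methoxy-5-[(2-methylbut-3-yn-2-yl)oxy]benzaldehyde F1. Heating in PhNEt2 (propargyl Claisen shift, hydrogen shift and oxa-electrocyclisation onto the only free ortho carbon) should give 8-benzyloxy-7-methoxy-2,2-dimethyl-2H-chromene-5-carbaldehyde F2. Acetalisation as in step 4 gives 2-(8-benzyloxy-7-methoxy-2,2-dimethyl-2H-chromen-5-yl)-5,5-dimethyl-1,3-dioxane F3. Jacobsen epoxidation (NaOCl, 4-phenylpyridine N-oxide, and the (salen)MnCl complex of (S,S)-N,N'-bis(3,5-di-tert-butylsalicylidene)cyclohexane-1,2-diamine, the enantiomer being chosen by analogy with simpler 2,2-dimethylchromenes) should give (3S,4S)-8-benzyloxy-5-(5,5-dimethyl-1,3-dioxan-2-yl)-3,4-epoxy-7-methoxy-2,2-dimethylchroman F4. LiAlH4 in THF delivers hydride to the benzylic C4 and leaves the C3–O bond and its configuration intact. This path is shorter than the main route, but it abandons the Dieckmann disconnection.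

**Step 5.** Substitution at the tertiary carbon by a phenoxide flanked by an allyl and a benzyloxy group may be slower than loss of HBr from the bromo ester, so the alkylation may stall. The fallback sets out from 6 and comes back at 8. The Bargellini reaction of 6 with 1,1,1-trichloro-2-methylpropan-2-ol and NaOH in acetone (phenoxide opening of the gem-dichloroepoxide at its tertiary carbon, then hydrolysis of the acyl chloride) should give 2-[2-allyl-6-benzyloxy-3-(5,5-dimethyl-1,3-dioxan-2-yl)-5-methoxyphenoxy]-2-methylpropanoic acid F5. Methylation with MeI and K2CO3 in DMF then gives 8.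

**Step 11.** Facial discrimination may be insufficient if the ring oxygen on C2 or the peri acetal perturbs the binding of the ketone to the catalyst. A second risk is reduction of the aldehyde if acid is added before all borane is destroyed. The fallback sets out from 14 and comes back at 15. NaBH4 in MeOH gives (3RS)-8-benzyloxy-5-(5,5-dimethyl-1,3-dioxan-2-yl)-7-methoxy-2,2-dimethylchroman-3-ol F6. The enantiomers are separated by preparative chromatography on a polysaccharide carbamate chiral phase, the (S)-enantiomer being 15. The (R)-enantiomer is oxidised back to 14 with Dess–Martin periodinane and recycled.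

**Step 14.** Trivalent thallium may oxidise the electron-rich rings. The C3 hydroxyl may capture the benzylic cation at Cβ through a six-membered ring and slow the aryl shift. The free ring A phenol may divert the enone toward an aurone. The fallback avoids the cationic rearrangement and uses the deoxybenzoin construction; it sets out from 16 and comes back at 22. Reductive cyanation of 16 with TosMIC (KOC(CH3)3, DME, −30 °C; then MeOH, reflux) should give 2-[(3S)-8-benzyloxy-3-hydroxy-7-methoxy-2,2-dimethylchroman-5-yl]acetonitrile F7. Hoesch acylation of phloroglucinol (ZnCl2, HCl, Et2O, 0 °C; then hot water) gives 2-[(3S)-8-benzyloxy-3-hydroxy-7-methoxy-2,2-dimethylchroman-5-yl]-1-(2,4,6-trihydroxyphenyl)ethanone F8. One-carbon insertion and ring closure with N,N-dimethylformamide dimethyl acetal in THF gives 3-[(3S)-8-benzyloxy-3-hydroxy-7-methoxy-2,2-dimethylchroman-5-yl]-5,7-dihydroxy-4H-chromen-4-one F9. Hydrogenolysis as in step 15 gives 22.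

**Step 7.** Partial opening of the acetal at the pH of the chlorite oxidation would expose the aryl aldehyde to over-oxidation. The fallback bypasses the free acid and any acidic medium; it sets out from 10 and comes back at 12. The aldehyde is converted directly into the methyl ester with I2 and KOH in MeOH at 0 °C (oxidation of the hemiacetal), so step 8 is no longer needed.

## Further compounds

F1 | step 9 | 4-benzyloxy-3-methoxy-5-[(2-methylbut-3-yn-2-yl)oxy]benzaldehyde | COc1cc(C=O)cc(OC(C)(C)C#C)c1OCc1ccccc1
F2 | step 9 | 8-benzyloxy-7-methoxy-2,2-dimethyl-2H-chromene-5-carbaldehyde | COc1cc(C=O)c2C=CC(C)(C)Oc2c1OCc1ccccc1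
F3 | step 9 | 2-(8-benzyloxy-7-methoxy-2,2-dimethyl-2H-chromen-5-yl)-5,5-dimethyl-1,3-dioxane | COc1cc(C2OCC(C)(C)CO2)c2C=CC(C)(C)Oc2c1OCc1ccccc1
F4 | step 9 | (3S,4S)-8-benzyloxy-5-(5,5-dimethyl-1,3-dioxan-2-yl)-3,4-epoxy-7-methoxy-2,2-dimethylchroman | COc1cc(C2OCC(C)(C)CO2)c2c(c1OCc1ccccc1)OC(C)(C)[C@H]1O[C@@H]21
F5 | step 5 | 2-[2-allyl-6-benzyloxy-3-(5,5-dimethyl-1,3-dioxan-2-yl)-5-methoxyphenoxy]-2-methylpropanoic acid | OC(=O)C(C)(C)Oc1c(CC=C)c(C2OCC(C)(C)CO2)cc(OC)c1OCc1ccccc1
F6 | step 11 | (3RS)-8-benzyloxy-5-(5,5-dimethyl-1,3-dioxan-2-yl)-7-methoxy-2,2-dimethylchroman-3-ol (racemate) | COc1cc(C2OCC(C)(C)CO2)c2c(c1OCc1ccccc1)OC(C)(C)C(O)C2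
F7 | step 14 | 2-[(3S)-8-benzyloxy-3-hydroxy-7-methoxy-2,2-dimethylchroman-5-yl]acetonitrile | COc1cc(CC#N)c2c(c1OCc1ccccc1)OC(C)(C)[C@@H](O)C2
F8 | step 14 | 2-[(3S)-8-benzyloxy-3-hydroxy-7-methoxy-2,2-dimethylchroman-5-yl]-1-(2,4,6-trihydroxyphenyl)ethanone | COc1cc(CC(=O)c2c(O)cc(O)cc2O)c2c(c1OCc1ccccc1)OC(C)(C)[C@@H](O)C2
F9 | step 14 | 3-[(3S)-8-benzyloxy-3-hydroxy-7-methoxy-2,2-dimethylchroman-5-yl]-5,7-dihydroxy-4H-chromen-4-one | COc1cc(-c2coc3cc(O)cc(O)c3c2=O)c2c(c1OCc1ccccc1)OC(C)(C)[C@@H](O)C2
F0 | step 7 | none | none
A1 | alternative 1 | (3S)-5-(5,7-diacetoxy-4-oxo-4H-chromen-3-yl)-8-hydroxy-7-methoxy-2,2-dimethylchroman-3-yl acetate | COc1cc(-c2coc3cc(OC(C)=O)cc(OC(C)=O)c3c2=O)c2c(c1O)OC(C)(C)[C@@H](OC(C)=O)C2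
A2 | alternative 1 | (2S)-1-[2-(5,7-diacetoxy-4-oxo-4H-chromen-3-yl)-5-hydroxy-4-methoxyphenyl]-3-hydroxy-3-methylbutan-2-yl acetate | COc1cc(-c2coc3cc(OC(C)=O)cc(OC(C)=O)c3c2=O)c(C[C@H](OC(C)=O)C(C)(C)O)cc1O
A3 | alternative 2 | 3-[(3S)-8-benzyloxy-3-(tert-butyldimethylsilyloxy)-7-methoxy-2,2-dimethylchroman-5-yl]-5,7-difluoro-4H-chromen-4-one | O=c1c(-c2cc(OC)c(OCc3ccccc3)c3OC(C)(C)[C@@H](O[Si](C)(C)C(C)(C)C)Cc23)coc2cc(F)cc(F)c12
A4 | alternative 2 | 2-[(3S)-8-benzyloxy-3-(tert-butyldimethylsilyloxy)-7-methoxy-2,2-dimethylchroman-5-yl]-3-hydroxy-1-(2,4,6-trifluorophenyl)prop-2-en-1-one | OC=C(C(=O)c1c(F)cc(F)cc1F)c1cc(OC)c(OCc2ccccc2)c2OC(C)(C)[C@@H](O[Si](C)(C)C(C)(C)C)Cc12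
A5 | alternative 3 | methyl 2-[(3S)-8-benzyloxy-3-hydroxy-7-methoxy-2,2-dimethylchroman-5-yl]acetate | COC(=O)Cc1cc(OC)c(OCc2ccccc2)c2OC(C)(C)[C@@H](O)Cc12
A6 | alternative 3 | methyl 2-[4-benzyloxy-3-methoxy-5-({2-[(2S)-oxiran-2-yl]propan-2-yl}oxy)phenyl]acetate | COC(=O)Cc1cc(OC)c(OCc2ccccc2)c(OC(C)(C)[C@@H]2CO2)c1
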